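**Plan**
1. Locants (this answer only): lactone C1(=O)–C2=C3–C4(OH); ring A = cyclohexane C4–C9; ring B = cyclohexene C2/C3/C4/C9/C10/C15; ring C = cyclopentane C10–C13 + C15 (13-Me); ring D = lactone O/C1/C2/C15/C13; ring E = piperidine N1'–C6' (6'-Me, N-acetyl).
2. Enabling feature: in ring B, C3 is the β-carbon of the α-alkylidene lactone (C1=O, C2=C3) and C4 is a tertiary carbinol γ to C1. Ring B is therefore the formal adduct of the vinylic C3–H of an exo-methylene lactone across a C4 ketone; the cis-fused rings C/D hold C2 and the C10 substituent on one face.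
3. Cuts, in order: C3–C4 (ring B) to keto exo-methylene lactone 26; C3 (=CH2) and N-acetyl; C12–C2' (Suzuki–Miyaura, then hydrogenation); C9–C10 (aza-enolate Michael addition to dienone 8); C2=C15 (Horner–Wadsworth–Emmons) back to 2-methylcyclopentane-1,3-dione.
4. Forward: ring C is bought, ring D is closed (step 4), ring A is joined at C9–C10 (step 7), ring E is joined at C12–C2' (step 11), and ring B is closed last (step 16) by a carbene-catalysed β-umpolung cycloisomerisation.
5. Stereochemistry: C13 by desymmetrising transfer hydrogenation; C10 by attack anti to 13-Me; C9 by the SAMP auxiliary; C15 and C12 by hydride/hydrogen delivery to the convex face; C6' from (S)-6-methylpiperidin-2-one and C2' cis to it by hydrogenation; C4 in the ring closure.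

Key step: step 16

Remarks: (S)-6-methylpiperidin-2-one (16), SAMP (10) and the triazolylidene precursor are taken as commercial. Hydrazone C=N geometry has no consequence and is drawn E. In step 3 the catalyst antipode that reduces the carbonyl shown is fixed in the first run; the (R,R) complex is used if the sense is opposite.

**Step 1**
Reactants: 1 2-methylcyclopentane-1,3-dione
Product: 2 2-hydroxy-2-methylcyclopentane-1,3-dione
Conditions: dimethyldioxirane (acetone solution, 1.2 equiv), acetone, 0 °C to rt
Reagents that add atoms: dimethyldioxirane, CC1(C)OO1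
Why: The dione reacts as its enol, whose C=C is epoxidised and collapses to the tertiary α-hydroxy dione (dioxirane α-hydroxylation of 1,3-dicarbonyl compounds); no stereocentre arises because the mirror plane is kept.

**Step 2**
Reactants: 2 2-hydroxy-2-methylcyclopentane-1,3-dione; 3 2-(diethoxyphosphoryl)acetic acid
Product: 4 1-methyl-2,5-dioxocyclopentyl 2-(diethoxyphosphoryl)acetate
Conditions: DCC, DMAP (cat.), CH2Cl2, 0 °C to rt
Reagents that add atoms: none
Why: Steglich esterification acylates the hindered tertiary alcohol under neutral conditions that spare the base-sensitive 2-acyloxy-1,3-dione; the product is still achiral.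

**Step 3**
Reactants: 4 1-methyl-2,5-dioxocyclopentyl 2-(diethoxyphosphoryl)acetate
Product: 5 (1S,2S)-2-hydroxy-1-methyl-5-oxocyclopentyl 2-(diethoxyphosphoryl)acetate (hydroxyl cis to the acyloxy group)
Conditions: RuCl(p-cymene)[(S,S)-TsDPEN] (1 mol %), HCO2H/Et3N (5:2), CH2Cl2, 0 °C to rt, stopped at mono-reduction
Reagents that add atoms: none
Why: Asymmetric transfer hydrogenation of a 2,2-disubstituted cyclopentane-1,3-dione should reduce one of the two enantiotopic carbonyl groups, hydride entering anti to the larger acyloxy group, so the quaternary carbon (C13) becomes stereogenic under catalyst control; only the choice of carbonyl matters because the carbinol is oxidised again in step 5.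

**Step 4**
Reactants: 5 (1S,2S)-2-hydroxy-1-methyl-5-oxocyclopentyl 2-(diethoxyphosphoryl)acetate
Product: 6 (6S,6aR)-6-hydroxy-6a-methyl-4,5,6,6a-tetrahydro-2H-cyclopenta[b]furan-2-one (hydroxy butenolide, rings C and D)
Conditions: LiCl, DBU, MeCN, rt
Reagents that add atoms: none
Why: Intramolecular Horner–Wadsworth–Emmons olefination of the only remaining ketone closes the butenolide (ring D) through a five-membered transition state; the mild amine/LiCl base leaves the β-hydroxy ketone unit and C13 untouched.

**Step 5**
Reactants: 6 hydroxy butenolide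
Product: 8 (6aR)-6a-methyl-2H-cyclopenta[b]furan-2,6(6aH)-dione (dienone lactone), via keto butenolide 7 (not isolated)
Conditions: 2-iodoxybenzoic acid (IBX, 3.5 equiv), DMSO/fluorobenzene (1:2), rt then 70 °C
Reagents that add atoms: none
Why: IBX oxidises the secondary alcohol to ketone 7 and on warming dehydrogenates it to the enone (IBX α,β-desaturation of ketones); C13 is quaternary, so the new double bond can only form at C10=C11.

**Step 6**
Reactants: 9 cyclohexanone; 10 (S)-1-amino-2-(methoxymethyl)pyrrolidine (SAMP)
Product: 11 cyclohexanone SAMP hydrazone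
Conditions: neat, 60 °C, 12 h, then distillation
Reagents that add atoms: none
Why: Condensation of the ketone with the hydrazine auxiliary gives the hydrazone, which serves both as the chiral nucleophile precursor and as the mask of the ring-A ketone.

**Step 7**
Reactants: 11 cyclohexanone SAMP hydrazone; 8 dienone lactone
Product: 14 C12 alkenyl triflate of the C10 Michael adduct (butenolide intact; ring A attached at C9 anti to 13-Me; ring-A ketone masked as SAMP hydrazone), via lithium aza-enolate 12 (not isolated), via lithium enolate 13 (not isolated)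
Conditions: LiN(i-Pr)2, THF, 0 °C; then 8, THF, −100 to −78 °C; then N-(5-chloropyridin-2-yl)bis(trifluoromethanesulfonyl)imide, −78 to 0 °C; aq. NH4Cl
Reagents that add atoms: N-(5-chloropyridin-2-yl)bis(trifluoromethanesulfonyl)imide, O=S(=O)(N(c1ccc(Cl)cn1)S(=O)(=O)C(F)(F)F)C(F)(F)F
Why: Michael addition of a lithiated SAMP hydrazone to the enone β-carbon C10, then O-triflation of the C12 enolate; C9 (S) is set by the auxiliary (acceptor enters the aza-enolate face opposite the chelated methoxymethyl arm), C10 by the substrate (attack anti to the angular 13-methyl of the nearly flat dienone), and 1,2-addition is held back by the quaternary C13 next to the ketone.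

**Step 8**
Reactants: 14 C12 alkenyl triflate with butenolide
Product: 15 C12 alkenyl triflate with saturated cis-fused lactone (H15 syn to 13-Me)
Conditions: Cu(OAc)2·H2O (5 mol %), 1,2-bis(diphenylphosphino)benzene (5 mol %), (EtO)2MeSiH (3 equiv), t-BuOH (3 equiv), toluene, rt
Reagents that add atoms: none
Why: Phosphine-ligated copper hydride conjugate reduction of the β,β-disubstituted butenolide delivers hydride to C15 on the 13-methyl face, the only mode that gives the strain-free cis-fused rings C/D, and leaves the alkenyl triflate and hydrazone alone.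

**Step 9**
Reactants: 16 (S)-6-methylpiperidin-2-one
Product: 17 tert-butyl (S)-2-methyl-6-oxopiperidine-1-carboxylate
Conditions: Boc2O, DMAP, Et3N, CH2Cl2, rt
Reagents that add atoms: di-tert-butyl dicarbonate, CC(C)(C)OC(=O)OC(=O)OC(C)(C)C
Why: N-acylation of the lactam as its carbamate activates the ring α-position for enolisation and keeps the C6' stereocentre.

**Step 10**
Reactants: 17 tert-butyl (S)-2-methyl-6-oxopiperidine-1-carboxylate
Product: 18 tert-butyl (S)-2-methyl-6-(trifluoromethylsulfonyloxy)-3,4-dihydro-2H-pyridine-1-carboxylate
Conditions: KN(SiMe3)2, THF, −78 °C; PhNTf2, −78 to 0 °C; aq. NH4Cl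
Reagents that add atoms: N-phenylbis(trifluoromethanesulfonimide), O=S(=O)(N(c1ccccc1)S(=O)(=O)C(F)(F)F)C(F)(F)F
Why: O-triflation of the potassium enolate of an N-alkoxycarbonyl lactam gives the lactam-derived alkenyl triflate, an established class of cross-coupling partner.

**Step 11**
Reactants: 15 C12 alkenyl triflate with saturated lactone; 18 lactam-derived alkenyl triflate
Product: 20 amido-diene (C12 of ring C bonded to C2' of the N-Boc 6'-methyl tetrahydropyridine), via pinacol boronate 19 (not isolated)
Conditions: B2pin2, PdCl2(dppf) (5 mol %), KOAc, 1,4-dioxane, 80 °C; then 18, aq. K3PO4, 60 °C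
Reagents that add atoms: none
Why: Miyaura borylation of the hindered alkenyl triflate and Suzuki–Miyaura coupling with the second alkenyl triflate in one pot form the C12–C2' bond between two sp2 carbons, so no stereocentre is at stake.

**Step 12**
Reactants: 20 amido-diene
Product: 21 N-Boc piperidine (12R, 2'S, 6'S; all ring-C substituents cis; hydrazone retained)
Conditions: H2 (3 atm), 10% Pd/C, EtOAc, rt
Reagents that add atoms: none
Why: Heterogeneous hydrogenation should add hydrogen to the ring-C alkene from the convex face of the cis-fused rings C/D (setting C12) and to the ene-carbamate anti to the pseudo-axial 6'-methyl group (A(1,3) strain with N-Boc, giving the 2',6'-cis piperidine); the dialkylhydrazone is expected to survive neutral conditions.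

**Step 13**
Reactants: 21 N-Boc piperidine lactone
Product: 23 2-methylene lactone (C2=C3H2; hydrazone and N-Boc retained), via sodium formyl enolate 22 (not isolated)
Conditions: NaH, HCO2Et, THF, 0 °C to rt; then paraformaldehyde, THF, 65 °C
Reagents that add atoms: formaldehyde (from paraformaldehyde), C=O
Why: Claisen formylation of the lactone at C2, aldol reaction of the formyl enolate with formaldehyde and loss of formate (the formylation–formaldehyde α-methylenation of lactones) install C3 as the exo-methylene group, while the hydrazone keeps the more acidic ring-A ketone masked.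

**Step 14**
Reactants: 23 2-methylene lactone hydrazone
Product: 24 keto 2-methylene lactone (N-Boc)
Conditions: saturated aq. oxalic acid, Et2O, rt
Reagents that add atoms: water, O
Why: Two-phase oxalic acid hydrolysis of the SAMP hydrazone should free the ketone without epimerising C9 and carries the auxiliary into the aqueous phase as its salt, away from the Michael-acceptor lactone.

**Step 15**
Reactants: 24 keto 2-methylene lactone (N-Boc)
Product: 26 N-acetyl keto exo-methylene lactone (cyclisation precursor), via piperidinium trifluoroacetate 25 (not isolated)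
Conditions: CF3CO2H, CH2Cl2, 0 °C; evaporate; Ac2O, Et3N, DMAP (cat.), CH2Cl2, 0 °C to rt
Reagents that add atoms: acetic anhydride, CC(=O)OC(C)=O
Why: Acidolysis of the tert-butyl carbamate and N-acetylation of the secondary amine; base is added only with the anhydride present, so the amine is acylated before it can add to the exo-methylene lactone.

**Step 16**
Reactants: 26 N-acetyl keto exo-methylene lactone
Product: 27 target (CNP0529632.1)
Conditions: 1,3,4-triphenyl-1,2,4-triazol-5-ylidene (20 mol %, released from its 5-methoxy-4,5-dihydro adduct), 1,4-dioxane (0.01 M), 80 °C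
Reagents that add atoms: none
Why: Proposed new method: the triazolylidene adds to C3 of the exo-methylene lactone, a 1,2-proton shift from C3 to C2 gives the ene-1,1-diamine (deoxy-Breslow) intermediate in which C3 is nucleophilic, C3 attacks the C4 ketone in an aldol-type addition, and deprotonation at C2 with loss of the azolium from C3 (E1cB) restores C2=C3 and the catalyst, so the vinylic C3–H has formally added across C4=O. The closest known reaction type is the carbene-catalysed β-umpolung of acrylates, shown for intramolecular β-alkylation with tethered alkyl halides and for tail-to-tail dimerisation of methacrylates and α-methylene-γ-butyrolactone; a ketone as the electrophile is the untested part. Ring B closes by formation of the C3–C4 bond in a 6-(enolexo)-exo-trig mode, the enamine-type double bond lying outside the forming ring. The only new stereocentre, C4, should be controlled by ring A and C9: the C9–C10 bond is equatorial, the addition is reversible until the azolium leaves, and the chair-like transition state with C3 entering equatorially gives trans-fused rings A/B with the hydroxyl axial and cis to the C9–C10 bond. The step needs cyclisation to outrun intermolecular conjugate-addition chain growth and the ketone to react in preference to the lactone and amide carbonyls; high dilution, the weakly basic triazolylidene (which favours proton transfer over chain growth and should not epimerise C9) and the cis arrangement of C2 and the C10 substituent on ring C, which holds C3 within reach of C4 only, should secure this.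

**Compound list**
1 | 2-methylcyclopentane-1,3-dione | CC1C(=O)CCC1=O | starting material
2 | 2-hydroxy-2-methylcyclopentane-1,3-dione | CC1(O)C(=O)CCC1=O | intermediate
3 | 2-(diethoxyphosphoryl)acetic acid | OC(=O)CP(=O)(OCC)OCC | starting material
4 | 1-methyl-2,5-dioxocyclopentyl 2-(diethoxyphosphoryl)acetate | CC1(OC(=O)CP(=O)(OCC)OCC)C(=O)CCC1=O | intermediate
5 | (1S,2S)-2-hydroxy-1-methyl-5-oxocyclopentyl 2-(diethoxyphosphoryl)acetate | C[C@]1(OC(=O)CP(=O)(OCC)OCC)[C@@H](O)CCC1=O | intermediate
6 | (6S,6aR)-6-hydroxy-6a-methyl-4,5,6,6a-tetrahydro-2H-cyclopenta[b]furan-2-one | C[C@@]12OC(=O)C=C1CC[C@@H]2O | intermediate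
7 | (6aR)-6a-methyl-4,5-dihydro-2H-cyclopenta[b]furan-2,6(6aH)-dione (keto butenolide) | C[C@@]12OC(=O)C=C1CCC2=O | intermediate
8 | (6aR)-6a-methyl-2H-cyclopenta[b]furan-2,6(6aH)-dione (dienone lactone) | C[C@@]12OC(=O)C=C1C=CC2=O | intermediate
9 | cyclohexanone | O=C1CCCCC1 | starting material
10 | (S)-1-amino-2-(methoxymethyl)pyrrolidine (SAMP) | COC[C@@H]1CCCN1N | starting material
11 | (S)-N-cyclohexylidene-2-(methoxymethyl)pyrrolidin-1-amine (cyclohexanone SAMP hydrazone) | COC[C@@H]1CCCN1N=C1CCCCC1 | intermediate
12 | lithium aza-enolate of 11 | COC[C@@H]1CCCN1[N-]C1=CCCCC1.[Li+] | intermediate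
13 | lithium C12 enolate of the C10 Michael adduct (butenolide intact, 9S) | C[C@@]12OC(=O)C=C1[C@H]([C@@H]3CCCC/C3=N\N4CCC[C@H]4COC)C=C2[O-].[Li+] | intermediate
14 | C12 alkenyl triflate of the Michael adduct (butenolide; ring A at C10 anti to 13-Me; 9S; SAMP hydrazone) | C[C@@]12OC(=O)C=C1[C@H]([C@@H]3CCCC/C3=N\N4CCC[C@H]4COC)C=C2OS(=O)(=O)C(F)(F)F | intermediate
15 | C12 alkenyl triflate with saturated cis-fused lactone (H15 syn to 13-Me) | C[C@@]12OC(=O)C[C@@H]1[C@H]([C@@H]3CCCC/C3=N\N4CCC[C@H]4COC)C=C2OS(=O)(=O)C(F)(F)F | intermediate
16 | (S)-6-methylpiperidin-2-one | C[C@H]1CCCC(=O)N1 | starting material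
17 | tert-butyl (S)-2-methyl-6-oxopiperidine-1-carboxylate | C[C@H]1CCCC(=O)N1C(=O)OC(C)(C)C | intermediate
18 | tert-butyl (S)-2-methyl-6-(trifluoromethylsulfonyloxy)-3,4-dihydro-2H-pyridine-1-carboxylate | C[C@H]1CCC=C(OS(=O)(=O)C(F)(F)F)N1C(=O)OC(C)(C)C | intermediate
19 | C12 pinacol boronate of the saturated lactone | C[C@@]12OC(=O)C[C@@H]1[C@H]([C@@H]3CCCC/C3=N\N4CCC[C@H]4COC)C=C2B5OC(C)(C)C(C)(C)O5 | intermediate
20 | amido-diene (C12 bonded to C2' of the N-Boc 6'-methyl-tetrahydropyridine) | C[C@@]12OC(=O)C[C@@H]1[C@H]([C@@H]3CCCC/C3=N\N4CCC[C@H]4COC)C=C2C5=CCC[C@H](C)N5C(=O)OC(C)(C)C | intermediate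
21 | N-Boc 2',6'-cis piperidine lactone (12R, 2'S, 6'S; hydrazone retained) | C[C@@]12OC(=O)C[C@@H]1[C@H]([C@@H]3CCCC/C3=N\N4CCC[C@H]4COC)C[C@@H]2[C@@H]5CCC[C@H](C)N5C(=O)OC(C)(C)C | intermediate
22 | sodium enolate of the 2-formyl lactone | C[C@@]12OC(=O)C(=C[O-])[C@@H]1[C@H]([C@@H]3CCCC/C3=N\N4CCC[C@H]4COC)C[C@@H]2[C@@H]5CCC[C@H](C)N5C(=O)OC(C)(C)C.[Na+] | intermediate
23 | 2-methylene lactone (hydrazone, N-Boc) | C[C@@]12OC(=O)C(=C)[C@@H]1[C@H]([C@@H]3CCCC/C3=N\N4CCC[C@H]4COC)C[C@@H]2[C@@H]5CCC[C@H](C)N5C(=O)OC(C)(C)C | intermediate
24 | keto 2-methylene lactone (N-Boc) | C[C@@]12OC(=O)C(=C)[C@@H]1[C@H]([C@@H]3CCCCC3=O)C[C@@H]2[C@@H]4CCC[C@H](C)N4C(=O)OC(C)(C)C | intermediate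
25 | piperidinium trifluoroacetate of the keto 2-methylene lactone | C[C@@]12OC(=O)C(=C)[C@@H]1[C@H]([C@@H]3CCCCC3=O)C[C@@H]2[C@@H]4CCC[C@H](C)[NH2+]4.[O-]C(=O)C(F)(F)F | intermediate
26 | N-acetyl keto exo-methylene lactone (rings A, C, D, E in place; C3 = exo-CH2; C4 = ketone) | C[C@@]12OC(=O)C(=C)[C@@H]1[C@H]([C@@H]3CCCCC3=O)C[C@@H]2[C@@H]4CCC[C@H](C)N4C(C)=O | intermediate
27 | CNP0529632.1 | CC(=O)N1[C@@H](C)CCC[C@H]1[C@H]1C[C@@H]2[C@H]3C(=C[C@]4(O)CCCC[C@@H]24)C(=O)O[C@@]13C | target

**Step count and risks**
Total steps: 16. Longest linear sequence: 13 (steps 1–5, 7, 8, 11–16).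

Step 16 (Proposed new method). What may go wrong: chain-growth oligomerisation of the exo-methylene lactone, failure of the carbene-bound C3 nucleophile to add to the hindered ketone, or base-induced epimerisation at C9 before closure. The fallback sets out from 26. Addition of vinylmagnesium bromide with CeCl3 (THF, −78 °C) to the ring-A ketone from the equatorial side should give the tertiary allylic alcohol F1. Ring-closing metathesis of its two terminal alkenes with the second-generation Hoveyda–Grubbs catalyst (toluene, 80 °C) would close ring B at C2=C3 and arrive at 27.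

Step 7. What may go wrong: competing 1,2-addition of the aza-enolate to the carbonyl groups of 8, or a mismatch between the auxiliary and the facial bias of 8 that erodes selectivity at C9 and C10. The fallback sets out from 8. A Mukaiyama–Michael addition of 1-(trimethylsilyloxy)cyclohexene (Me3SiOSO2CF3 cat., CH2Cl2, −78 °C), which is 1,4-selective and involves no auxiliary, would give the silyl enol ether F2, the 9S epimer being separated from its C9 epimer. CsF and PhNTf2 (DME, rt) would convert it into the keto triflate F3. Condensation of F3 with SAMP (10) at 60 °C comes back to the route at 14.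

Step 12. What may go wrong: addition of hydrogen across the ends of the amido-diene to leave a tetrasubstituted ene-carbamate that resists reduction, loss of facial control at C2', or reduction of the hydrazone C=N. The fallback sets out from 17 and boronate 19 (isolated here). Reduction of 17 with LiBHEt3 (THF, −78 °C) and methanolysis (MeOH, pyridinium p-toluenesulfonate) would give the N,O-acetal F4. BF3·OEt2 (CH2Cl2, −78 to 0 °C) would turn F4 into the N-acyliminium ion, which 19 alkenylates at C2' from the axial direction, cis to the 6'-methyl group, to give the alkenyl piperidine F5. Hydrogenation of the single remaining ring-C alkene of F5 (H2, Pd/C, EtOAc) from the convex face comes back to the route at 21.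

**Further compounds**
F1 | step 16 | tertiary allylic alcohol from 26 (C4 vinyl equatorial, hydroxyl axial and cis to the C9–C10 bond) | C[C@@]12OC(=O)C(=C)[C@@H]1[C@H]([C@@H]3CCCC[C@@]3(O)C=C)C[C@@H]2[C@@H]4CCC[C@H](C)N4C(C)=O
F2 | step 7 | C12 trimethylsilyl enol ether of the Michael adduct with free ring-A ketone | C[C@@]12OC(=O)C=C1[C@H]([C@@H]3CCCCC3=O)C=C2O[Si](C)(C)C
F3 | step 7 | C12 alkenyl triflate of the Michael adduct with free ring-A ketone | C[C@@]12OC(=O)C=C1[C@H]([C@@H]3CCCCC3=O)C=C2OS(=O)(=O)C(F)(F)F
F4 | step 12 | tert-butyl (6S)-2-methoxy-6-methylpiperidine-1-carboxylate (mixture at C2) | COC1CCC[C@H](C)N1C(=O)OC(C)(C)C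
F5 | step 12 | N-Boc 2',6'-cis piperidine with the ring-C alkene C11=C12 still in place | C[C@@]12OC(=O)C[C@@H]1[C@H]([C@@H]3CCCC/C3=N\N4CCC[C@H]4COC)C=C2[C@@H]5CCC[C@H](C)N5C(=O)OC(C)(C)C
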